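**Retrosynthetic overview**

1. Numbering: ring A (anisole ring) has C1 (OMe), C2 (Br), C4 (Br), C6 (O to ring B); ring B (phenol ring) has C1′ (OH), C2′, C3′, C5′ (Br), C6′ (O to ring A). The strategy rests on ring A: its oxygens sit on adjacent C1 and C6 and C2 carries bromine where a 3-aryloxysalicylic acid carries CO2H, so C2–Br comes from ipso-bromodecarboxylation and C4–Br from bromination para to the C1 oxygen.
2. Ring A is cut at C2–C3 and C5–C6: C1, C2, C6 and the carboxyl carbon come from a 4-aryloxy-1,3-bis(trimethylsilyloxy)diene, C3–C5 from 1,1,3,3-tetramethoxypropane (3+3 cyclocondensation to a methyl 3-aryloxysalicylate).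
3. The ring B–O–C6 bond is traced back to O-alkylation of a phenoxide by methyl 4-chloroacetoacetate, so the hindered diaryl ether is never made by arylation.
4. Ring B is an intact benzene ring from 3-bromo-2-hydroxybenzaldehyde and carries all three bromines and a benzyl ether before the ether bond is made (C2′–Br bought, C6′–O by Baeyer–Villiger oxidation, C3′/C5′–Br by hydroxyl-directed bromination), because a late bromination ortho to the C1′ hydroxyl would compete with the para position C4′.
5. Order of rings: ring B (starting material), then ring A (step 7); end game: saponification, bromodecarboxylation, O-methylation, debenzylation.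

Key step: step 7

Remark on the chemistry: silyl enol ether 9, dienolate 10 and diene 11 are expected as mixtures of double-bond isomers, which is of no consequence because this geometry is lost when ring A becomes aromatic; their SMILES are therefore written without configuration.

**Route**

Step 1
Reactants: 1 3-bromo-2-hydroxybenzaldehyde
Product: 2 2-(benzyloxy)-3-bromobenzaldehyde
Conditions: BnBr, K2CO3, DMF, 20 °C
Reagents that add atoms: benzyl bromide, BrCc1ccccc1
Why: Williamson etherification: the acidic salicylaldehyde hydroxyl is benzylated cleanly under carbonate conditions, which masks the future C1′ hydroxyl with a group that survives every later step and can be removed without hydrogenolysis.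

Step 2
Reactants: 2 2-(benzyloxy)-3-bromobenzaldehyde
Product: 4 2-(benzyloxy)-3-bromophenol, via 2-(benzyloxy)-3-bromophenyl formate 3 (not isolated)
Conditions: mCPBA, CH2Cl2, 0 → 20 °C; aq. NaHCO3; then K2CO3 (cat.), MeOH, 20 °C
Reagents that add atoms: 3-chloroperoxybenzoic acid, OOC(=O)c1cccc(Cl)c1
Why: Baeyer–Villiger (Dakin-type) oxidation: the ortho-alkoxyaryl group migrates in preference to hydrogen to give aryl formate 3, and its methanolysis frees the oxygen that will become the ether oxygen on C6′, next to the benzyloxy carbon, with no regiochemical choice.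

Step 3
Reactants: 4 2-(benzyloxy)-3-bromophenol
Product: 6 2-(benzyloxy)-3,4,6-tribromophenol, via 2-(benzyloxy)-3,4-dibromophenol 5 (not isolated)
Conditions: NBS (2.1 equiv), MeCN, 0 → 20 °C
Reagents that add atoms: N-bromosuccinimide, O=C1CCC(=O)N1Br
Why: Electrophilic aromatic bromination: the free hydroxyl directs both bromines to its para and free ortho positions (C3′ and C5′ of ring B), whereas C4′ is meta to the hydroxyl and para only to a benzyloxy group that is twisted out of conjugation by its two ortho neighbours.

Step 4
Reactants: 6 2-(benzyloxy)-3,4,6-tribromophenol; 7 methyl 4-chloro-3-oxobutanoate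
Product: 8 methyl 4-[2-(benzyloxy)-3,4,6-tribromophenoxy]-3-oxobutanoate
Conditions: K2CO3 (1.05 equiv), KI (0.1 equiv), acetone, 20 → 50 °C
Reagents that add atoms: none
Why: Williamson-type SN2 O-alkylation of a phenoxide by an α-chloro ketone (iodide-assisted): the phenol is several pKa units more acidic than the β-keto ester, so one equivalent of carbonate gives the phenoxide while the chloro ketone stays un-enolised and highly electrophilic, and the crowded ether oxygen is bonded to a primary sp3 carbon.

Step 5
Reactants: 8 methyl 4-[2-(benzyloxy)-3,4,6-tribromophenoxy]-3-oxobutanoate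
Product: 9 methyl 4-[2-(benzyloxy)-3,4,6-tribromophenoxy]-3-(trimethylsilyloxy)but-2-enoate
Conditions: Me3SiCl (1.5 equiv), Et3N (1.6 equiv), toluene, 20 °C, 48 h
Reagents that add atoms: chlorotrimethylsilane, C[Si](C)(C)Cl
Why: O-Silylation of the enolised β-keto ester (silyl enol ether formation): the conjugated 3-silyloxy enoate is the favoured isomer under Me3SiCl/Et3N, and the ammonium salt is filtered off under argon so that no water meets the product.

Step 6
Reactants: 9 methyl 4-[2-(benzyloxy)-3,4,6-tribromophenoxy]-3-(trimethylsilyloxy)but-2-enoate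
Product: 11 4-[2-(benzyloxy)-3,4,6-tribromophenoxy]-1-methoxy-1,3-bis(trimethylsilyloxy)buta-1,3-diene, via lithium dienolate 10 (not isolated)
Conditions: LiN(iPr)2 (1.05 equiv), THF, −78 °C, 30 min; then Me3SiCl, −78 → 20 °C
Reagents that add atoms: chlorotrimethylsilane, C[Si](C)(C)Cl
Why: γ-Deprotonation of the vinylogous ester and O-silylation of the lithium dienolate (the standard route to 1,3-bis(silyloxy)-1,3-dienes): the γ-hydrogens on the aryloxy-bearing carbon are many pKa units more acidic than the lone ring B hydrogen between two bromines, so with at most 1.05 equiv of LiN(iPr)2 at −78 °C the bromoarene should stay untouched, and the moisture-sensitive diene is used crude.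

Step 7
Reactants: 11 4-[2-(benzyloxy)-3,4,6-tribromophenoxy]-1-methoxy-1,3-bis(trimethylsilyloxy)buta-1,3-diene; 12 1,1,3,3-tetramethoxypropane
Product: 15 methyl 3-[2-(benzyloxy)-3,4,6-tribromophenoxy]-2-hydroxybenzoate, via open-chain acetal adduct 13 (not isolated), via dimethoxycyclohexanone ester 14 (not isolated)
Conditions: Me3SiOTf (0.3 equiv), CH2Cl2, −78 → 20 °C, 12 h; then aq. HCl
Reagents that add atoms: none
Why: Me3SiOTf ionises one acetal of 12 to an oxocarbenium ion that is attacked by the terminal, aryloxy-bearing diene carbon of 11 (the future C6 of ring A) in a vinylogous Mukaiyama addition, giving 13 and the C5–C6 bond. Ionisation of the second acetal is followed by attack of the silyl enol ether carbon (the future C2), a 6-(enolendo)-exo-trig Mukaiyama-type closure that forms C2–C3 and ring A as ketone 14. Loss of two molecules of methanol and enolisation then aromatise the ring, which drives the sequence. The closest known reaction type is the formal 3+3 cyclocondensation of 1,3-bis(silyloxy)-1,3-dienes with 1,1,3,3-tetramethoxypropane to salicylates, known also for 4-aryloxy dienes. No stereocenter remains in 15, so the diastereomers of 13 and 14 are of no consequence. The only selectivity needed is carbon over oxygen attack at the two nucleophilic diene carbons, secured by the soft silyl enol ether termini, and the symmetrical three-carbon electrophile rules out regioisomers whichever bond forms first.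

Step 8
Reactants: 15 methyl 3-[2-(benzyloxy)-3,4,6-tribromophenoxy]-2-hydroxybenzoate
Product: 17 3-[2-(benzyloxy)-3,4,6-tribromophenoxy]-2-hydroxybenzoic acid, via sodium carboxylate 16 (not isolated)
Conditions: NaOH (3 equiv), MeOH–THF–H2O, 60 °C; then aq. HCl to pH 2
Reagents that add atoms: sodium hydroxide, [Na+].[OH-]
Why: Saponification (base hydrolysis of the ester by acyl–oxygen cleavage): the aryl ethers, the benzyl ether and the aryl bromides are inert to aqueous hydroxide at 60 °C, and the free carboxylic acid is what the ipso substitution needs.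

Step 9
Reactants: 17 3-[2-(benzyloxy)-3,4,6-tribromophenoxy]-2-hydroxybenzoic acid
Product: 19 2-[2-(benzyloxy)-3,4,6-tribromophenoxy]-4,6-dibromophenol, via 5-bromosalicylic acid 18 (not isolated)
Conditions: Br2 (2.1 equiv), NaHCO3, MeCN–H2O, 0 → 20 °C; then aq. Na2S2O3, aq. HCl
Reagents that add atoms: bromine, BrBr
Why: Electrophilic bromination followed by ipso-bromodecarboxylation of a salicylic acid (as in the classical conversion of salicylic acid into 2,4,6-tribromophenol): the phenoxide directs the first bromine to C4 (para) and the second to the carboxyl-bearing C2 (ortho), where the dienone loses CO2, while C6 is blocked by the aryloxy group and ring B, with no free hydroxyl and a single hydrogen flanked by two bromines, does not compete.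

Step 10
Reactants: 19 2-[2-(benzyloxy)-3,4,6-tribromophenoxy]-4,6-dibromophenol
Product: 20 3-(benzyloxy)-1,2,5-tribromo-4-(3,5-dibromo-2-methoxyphenoxy)benzene
Conditions: MeI (3 equiv), K2CO3, DMF, 20 → 40 °C
Reagents that add atoms: iodomethane, CI
Why: Williamson O-methylation: the acidic, di-ortho-substituted phenoxide is still readily alkylated by the small and reactive iodomethane, and nothing else in 19 is nucleophilic.

Step 11
Reactants: 20 3-(benzyloxy)-1,2,5-tribromo-4-(3,5-dibromo-2-methoxyphenoxy)benzene
Product: 22 2,3,5-tribromo-6-(3,5-dibromo-2-methoxyphenoxy)phenol, via aryloxydichloroborane 21 (not isolated)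
Conditions: BCl3 (2 equiv), pentamethylbenzene (3 equiv), CH2Cl2, −78 °C; then H2O
Reagents that add atoms: none
Why: Lewis acid-mediated benzyl ether cleavage with a cation scavenger: BCl3 ionises the benzyl–oxygen bond at −78 °C and pentamethylbenzene traps the benzyl cation by Friedel–Crafts alkylation, conditions that spare the aryl methyl ether, the diaryl ether and all five C–Br bonds, which hydrogenolysis would not.

**Compound list**

1 | 3-bromo-2-hydroxybenzaldehyde | O=Cc1cccc(Br)c1O | starting material
2 | 2-(benzyloxy)-3-bromobenzaldehyde | O=Cc1cccc(Br)c1OCc1ccccc1 | intermediate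
3 | 2-(benzyloxy)-3-bromophenyl formate | O=COc1cccc(Br)c1OCc1ccccc1 | intermediate (not isolated)
4 | 2-(benzyloxy)-3-bromophenol | Oc1cccc(Br)c1OCc1ccccc1 | intermediate
5 | 2-(benzyloxy)-3,4-dibromophenol | Oc1ccc(Br)c(Br)c1OCc1ccccc1 | intermediate (not isolated)
6 | 2-(benzyloxy)-3,4,6-tribromophenol | Oc1c(Br)cc(Br)c(Br)c1OCc1ccccc1 | intermediate
7 | methyl 4-chloro-3-oxobutanoate (methyl 4-chloroacetoacetate) | COC(=O)CC(=O)CCl | starting material
8 | methyl 4-[2-(benzyloxy)-3,4,6-tribromophenoxy]-3-oxobutanoate | COC(=O)CC(=O)COc1c(Br)cc(Br)c(Br)c1OCc1ccccc1 | intermediate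
9 | methyl 4-[2-(benzyloxy)-3,4,6-tribromophenoxy]-3-(trimethylsilyloxy)but-2-enoate (mixture of double-bond isomers) | COC(=O)C=C(O[Si](C)(C)C)COc1c(Br)cc(Br)c(Br)c1OCc1ccccc1 | intermediate
10 | lithium 4-[2-(benzyloxy)-3,4,6-tribromophenoxy]-1-methoxy-3-(trimethylsilyloxy)buta-1,3-dien-1-olate | [Li+].[O-]C(OC)=CC(O[Si](C)(C)C)=COc1c(Br)cc(Br)c(Br)c1OCc1ccccc1 | intermediate (not isolated)
11 | 4-[2-(benzyloxy)-3,4,6-tribromophenoxy]-1-methoxy-1,3-bis(trimethylsilyloxy)buta-1,3-diene (mixture of double-bond isomers) | COC(O[Si](C)(C)C)=CC(O[Si](C)(C)C)=COc1c(Br)cc(Br)c(Br)c1OCc1ccccc1 | intermediate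
12 | 1,1,3,3-tetramethoxypropane | COC(OC)CC(OC)OC | starting material
13 | methyl 4-[2-(benzyloxy)-3,4,6-tribromophenoxy]-5,7,7-trimethoxy-3-(trimethylsilyloxy)hept-2-enoate (mixture of stereoisomers) | COC(=O)C=C(O[Si](C)(C)C)C(Oc1c(Br)cc(Br)c(Br)c1OCc1ccccc1)C(OC)CC(OC)OC | intermediate (not isolated)
14 | methyl 3-[2-(benzyloxy)-3,4,6-tribromophenoxy]-4,6-dimethoxy-2-oxocyclohexane-1-carboxylate (mixture of diastereomers) | COC(=O)C1C(OC)CC(OC)C(Oc2c(Br)cc(Br)c(Br)c2OCc2ccccc2)C1=O | intermediate (not isolated)
15 | methyl 3-[2-(benzyloxy)-3,4,6-tribromophenoxy]-2-hydroxybenzoate | COC(=O)c1cccc(Oc2c(Br)cc(Br)c(Br)c2OCc2ccccc2)c1O | intermediate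
16 | sodium 3-[2-(benzyloxy)-3,4,6-tribromophenoxy]-2-hydroxybenzoate | [Na+].[O-]C(=O)c1cccc(Oc2c(Br)cc(Br)c(Br)c2OCc2ccccc2)c1O | intermediate (not isolated)
17 | 3-[2-(benzyloxy)-3,4,6-tribromophenoxy]-2-hydroxybenzoic acid | OC(=O)c1cccc(Oc2c(Br)cc(Br)c(Br)c2OCc2ccccc2)c1O | intermediate
18 | 3-[2-(benzyloxy)-3,4,6-tribromophenoxy]-5-bromo-2-hydroxybenzoic acid | OC(=O)c1cc(Br)cc(Oc2c(Br)cc(Br)c(Br)c2OCc2ccccc2)c1O | intermediate (not isolated)
19 | 2-[2-(benzyloxy)-3,4,6-tribromophenoxy]-4,6-dibromophenol | Oc1c(Br)cc(Br)cc1Oc1c(Br)cc(Br)c(Br)c1OCc1ccccc1 | intermediate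
20 | 3-(benzyloxy)-1,2,5-tribromo-4-(3,5-dibromo-2-methoxyphenoxy)benzene | COc1c(Br)cc(Br)cc1Oc1c(Br)cc(Br)c(Br)c1OCc1ccccc1 | intermediate
21 | dichloro[2,3,5-tribromo-6-(3,5-dibromo-2-methoxyphenoxy)phenoxy]borane | COc1c(Br)cc(Br)cc1Oc1c(Br)cc(Br)c(Br)c1OB(Cl)Cl | intermediate (not isolated)
22 | 2,3,5-tribromo-6-(3,5-dibromo-2-methoxyphenoxy)phenol | COc1c(Br)cc(Br)cc1Oc1c(Br)cc(Br)c(Br)c1O | target

**Step count**

Total steps: 11. Longest linear sequence: 11 steps (1 to 22); 7 and 12 are bought.

**Steps most likely to fail**

Step 7 (key step). The sequence may stop after the first addition, or the acid-labile diene may be protodesilylated faster than it reacts, so that little salicylate forms. The fallback builds the same two bonds stepwise and without silyl groups; it sets out from keto ester 8 and comes back at salicylate 15. Michael addition of 8 through its doubly activated carbon to acrolein (Et3N cat., CH2Cl2, 0 °C) should give methyl 4-[2-(benzyloxy)-3,4,6-tribromophenoxy]-3-oxo-2-(3-oxopropyl)butanoate F1. Intramolecular aldol condensation of the aryloxy-bearing carbon onto the aldehyde (p-TsOH cat., toluene, 80 °C) should give methyl 3-[2-(benzyloxy)-3,4,6-tribromophenoxy]-2-oxocyclohex-3-ene-1-carboxylate F2. Dehydrogenation with DDQ (dioxane, 80 °C) should aromatise it to 15.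

Step 6. LiN(iPr)2 may metalate ring B at C4′, the hydrogen between two bromines, leading to bromine migration or aryne formation, and the diene may hydrolyse during isolation. The fallback avoids a strong base altogether; it sets out from keto ester 8 and comes back at diene 11, replacing steps 5 and 6. Double soft enolisation with Me3SiOTf (2.3 equiv) and Et3N (2.6 equiv) in Et2O at 0 → 20 °C, the known one-flask route from 1,3-dicarbonyl compounds to 1,3-bis(silyloxy)dienes, should give 11 directly and makes no new compound on the way.

Step 9. Bromination may stop at acid 18 because ipso attack at the crowded C2 is slow, or excess bromine may oxidise the electron-rich phenoxide. The fallback separates decarboxylation from bromination; it sets out from acid 17 and comes back at phenol 19. Silver-catalysed protodecarboxylation (Ag2CO3 cat., AcOH cat., DMSO, 120 °C) should give 2-[2-(benzyloxy)-3,4,6-tribromophenoxy]phenol F3. Its free hydroxyl then directs NBS (2.1 equiv, MeCN, 0 °C) to the para and free ortho positions to give 19.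

**Further compounds**

F1 | step 7 | methyl 4-[2-(benzyloxy)-3,4,6-tribromophenoxy]-3-oxo-2-(3-oxopropyl)butanoate (racemic) | COC(=O)C(CCC=O)C(=O)COc1c(Br)cc(Br)c(Br)c1OCc1ccccc1
F2 | step 7 | methyl 3-[2-(benzyloxy)-3,4,6-tribromophenoxy]-2-oxocyclohex-3-ene-1-carboxylate (racemic) | COC(=O)C1CCC=C(Oc2c(Br)cc(Br)c(Br)c2OCc2ccccc2)C1=O
F0 | step 6 | none | none
F3 | step 9 | 2-[2-(benzyloxy)-3,4,6-tribromophenoxy]phenol | Oc1ccccc1Oc1c(Br)cc(Br)c(Br)c1OCc1ccccc1
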